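The target is the meso (2R,3S) form of 2,3-dimethyl-1,4-bis(4-hydroxy-3,5-dimethoxyphenyl)butane, so the whole stereochemical task is the relationship of the two methine hydrogens at C2 and C3. They are added last, as H2, to a (Z)-tetrasubstituted C2=C3 olefin. The route therefore rests on disconnecting the benzylic CH2–C2 bond at the olefin stage: a stereoretentive sp3–sp2 Suzuki–Miyaura coupling joins the O-benzylated syringylmethyl chloride to a tetrasubstituted alkenyl boronate that already carries the other arylmethyl group cis to boron (made by syn-benzylboration of but-2-yne). The step exploits the mirror plane through the C2–C3 bond that relates the two identical CH(CH3)CH2–aryl halves.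

Key step: step 4

Remark on the chemistry: the SMILES encodes (2R,3S) on a constitutionally symmetric chain, which is the achiral meso compound. Only relative configuration has to be controlled and no enantioselective step is needed. Butane numbering is used throughout: C1/C4 are the benzylic CH2 groups and C2/C3 the methine carbons.

Step 1
Reactants: 1 4-hydroxy-3,5-dimethoxybenzyl alcohol (syringyl alcohol)
Product: 2 [4-(benzyloxy)-3,5-dimethoxyphenyl]methanol
Conditions: BnBr, K2CO3, acetone, reflux
Reagents that add atoms: benzyl bromide BrCc1ccccc1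
Why: Williamson ether synthesis; carbonate deprotonates only the phenol, so O-benzylation should be selective over the benzylic alcohol.

Step 2
Reactants: 2 [4-(benzyloxy)-3,5-dimethoxyphenyl]methanol
Product: 3 2-(benzyloxy)-5-(chloromethyl)-1,3-dimethoxybenzene
Conditions: SOCl2, CH2Cl2, 0 °C to rt
Reagents that add atoms: thionyl chloride O=S(Cl)Cl
Why: Deoxychlorination of an electron-rich benzylic alcohol through its chlorosulfite should be fast and leave the aryl benzyl and methyl ethers intact; the chloride is used without chromatography.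

Step 3
Reactants: 3 2-(benzyloxy)-5-(chloromethyl)-1,3-dimethoxybenzene; 4 but-2-yne (excess)
Product: 5 2-[(2E)-4-[4-(benzyloxy)-3,5-dimethoxyphenyl]-3-methylbut-2-en-2-yl]-4,4,5,5-tetramethyl-1,3,2-dioxaborolane (arylmethyl and boryl groups cis)
Conditions: B2pin2, (SIMes)CuCl (5 mol%), KOtBu, THF, rt, sealed tube
Reagents that add atoms: bis(pinacolato)diboron CC1(C)OB(OC1(C)C)B1OC(C)(C)C(C)(C)O1
Why: Copper-catalysed three-component carboboration (benzylboration) of an internal alkyne should add boron and the arylmethyl group of 3 to the same face of but-2-yne (syn), giving the tetrasubstituted alkenyl boronate with CH2Ar and Bpin cis, and the symmetry of the alkyne removes any regiochemical question.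

Step 4
Reactants: 5 alkenyl boronate (arylmethyl and boryl cis); 3 2-(benzyloxy)-5-(chloromethyl)-1,3-dimethoxybenzene
Product: 6 (Z)-1,4-bis[4-(benzyloxy)-3,5-dimethoxyphenyl]-2,3-dimethylbut-2-ene
Conditions: Pd(OAc)2 (5 mol%), SPhos (10 mol%), K3PO4, THF/H2O (10:1), 60 °C
Reagents that add atoms: none
Why: Pd(0)/SPhos should add oxidatively to the benzylic C–Cl bond of 3, the phosphate-activated alkenyl boronate 5 transmetalates with retention at the sp2 carbon, and reductive elimination forges the ArCH2–C(sp2) bond. The closest known reaction type is the Suzuki–Miyaura coupling of alkenylboronic esters with benzylic halides. No ring is closed and no stereocentre is formed; the stereochemical element is the olefin geometry, controlled by the cis arylmethyl/boryl arrangement of 5, so the two arylmethyl groups should end cis (Z). This Z geometry is the latent meso configuration, because step 5 adds both hydrogens to one face. The step needs retention of geometry and no migration of the double bond toward either ring, which the configurational stability of the alkenyl–palladium species, the absence of β-hydrogens in the benzyl–palladium partner and the mild base should secure; the bulky electron-rich ligand should outpace protodeboronation and benzyl homocoupling.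

Step 5
Reactants: 6 (Z)-1,4-bis[4-(benzyloxy)-3,5-dimethoxyphenyl]-2,3-dimethylbut-2-ene
Product: 7 (2R,3S)-1,4-bis[4-(benzyloxy)-3,5-dimethoxyphenyl]-2,3-dimethylbutane (meso)
Conditions: H2 (10 bar), [Ir(cod)(PCy3)(py)]PF6 (5 mol%), CH2Cl2, rt
Reagents that add atoms: none
Why: Homogeneous iridium-catalysed (Crabtree-type) hydrogenation is among the few methods that saturate unfunctionalised tetrasubstituted olefins, and because both hydrogens are delivered to one face of the Z-olefin the two new stereocentres C2 and C3 should form as the (2R,3S) meso pair, with the aryl benzyl ethers untouched.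

Step 6
Reactants: 7 (2R,3S)-1,4-bis[4-(benzyloxy)-3,5-dimethoxyphenyl]-2,3-dimethylbutane (meso)
Product: 8 4,4'-[(2R,3S)-2,3-dimethylbutane-1,4-diyl]bis(2,6-dimethoxyphenol) (meso; CNP0314108.1)
Conditions: H2 (1 atm), 10% Pd/C, EtOAc/MeOH, rt
Reagents that add atoms: none
Why: Palladium-catalysed hydrogenolysis should cleave both aryl benzyl ethers to toluene and the free phenols without touching the non-epimerisable C2/C3 methines, the methyl ethers or the arenes.

Compound list
1 | 4-hydroxy-3,5-dimethoxybenzyl alcohol (syringyl alcohol) | COc1cc(CO)cc(OC)c1O | starting material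
2 | [4-(benzyloxy)-3,5-dimethoxyphenyl]methanol | COc1cc(CO)cc(OC)c1OCc1ccccc1 | intermediate
3 | 2-(benzyloxy)-5-(chloromethyl)-1,3-dimethoxybenzene | COc1cc(CCl)cc(OC)c1OCc1ccccc1 | intermediate
4 | but-2-yne | CC#CC | starting material
5 | 2-[(2E)-4-[4-(benzyloxy)-3,5-dimethoxyphenyl]-3-methylbut-2-en-2-yl]-4,4,5,5-tetramethyl-1,3,2-dioxaborolane (arylmethyl and boryl cis) | C/C(Cc1cc(OC)c(OCc2ccccc2)c(OC)c1)=C(\C)B1OC(C)(C)C(C)(C)O1 | intermediate
6 | (Z)-1,4-bis[4-(benzyloxy)-3,5-dimethoxyphenyl]-2,3-dimethylbut-2-ene | C/C(Cc1cc(OC)c(OCc2ccccc2)c(OC)c1)=C(\C)Cc1cc(OC)c(OCc2ccccc2)c(OC)c1 | intermediate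
7 | (2R,3S)-1,4-bis[4-(benzyloxy)-3,5-dimethoxyphenyl]-2,3-dimethylbutane (meso) | COc1cc(C[C@@H](C)[C@@H](C)Cc2cc(OC)c(OCc3ccccc3)c(OC)c2)cc(OC)c1OCc1ccccc1 | intermediate
8 | 4,4'-[(2R,3S)-2,3-dimethylbutane-1,4-diyl]bis(2,6-dimethoxyphenol) (meso) | COc1cc(C[C@@H](C)[C@@H](C)Cc2cc(OC)c(O)c(OC)c2)cc(OC)c1O | target

Total step count: 6. Longest linear sequence: 6 steps (1 → 2 → 3 → 5 → 6 → 7 → 8; chloride 3 enters twice, in steps 3 and 4).

Steps most likely to fail

Step 5. The tetrasubstituted double bond may migrate into conjugation with an aryl ring, or scramble between E and Z, before hydrogen is added, or the hindered olefin may not turn over. Either process erodes the meso outcome. The fallback abandons the olefin and sets the configuration by ring-controlled enolate alkylation; it sets out from 2 and 3 and returns at 8.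
- Alcohol 2 is oxidised (MnO2, CH2Cl2) to 4-(benzyloxy)-3,5-dimethoxybenzaldehyde F1.
- Zinc-mediated Barbier crotylation (crotyl bromide, Zn, THF/aq. NH4Cl) should give 1-[4-(benzyloxy)-3,5-dimethoxyphenyl]-2-methylbut-3-en-1-ol F2 as any syn/anti mixture.
- Hydroboration–oxidation (9-BBN; NaOH, H2O2) should give 1-[4-(benzyloxy)-3,5-dimethoxyphenyl]-2-methylbutane-1,4-diol F3.
- TEMPO/PhI(OAc)2 oxidative lactonisation should give 5-[4-(benzyloxy)-3,5-dimethoxyphenyl]-4-methyloxolan-2-one F4, racemic and as either C5 epimer.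
- The lithium enolate of F4 (LiHMDS, THF, −78 °C) is alkylated with chloride 3 (NaI) anti to the ring methyl group. This should give the 3,4-trans lactone 3-[4-(benzyloxy)-3,5-dimethoxybenzyl]-5-[4-(benzyloxy)-3,5-dimethoxyphenyl]-4-methyloxolan-2-one F5. The trans arrangement of F5 becomes the meso one once the benzylic lactone C–O bond is cut, so both enantiomers and both C5 epimers converge.
- Hydrogenolysis (H2, Pd/C, AcOH) should cleave that C–O bond and both benzyl ethers to 2-(4-hydroxy-3,5-dimethoxybenzyl)-4-(4-hydroxy-3,5-dimethoxyphenyl)-3-methylbutanoic acid F6.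
- BH3·THF should reduce the acid to 2-(4-hydroxy-3,5-dimethoxybenzyl)-4-(4-hydroxy-3,5-dimethoxyphenyl)-3-methylbutan-1-ol F7.
- I2/PPh3/imidazole should convert only the aliphatic hydroxyl into 4,4'-[2-(iodomethyl)-3-methylbutane-1,4-diyl]bis(2,6-dimethoxyphenol) F8.
- Hydrodeiodination (H2, Pd/C, Et3N, MeOH) should give 8.

Step 3. The copper–boryl species or tert-butoxide may substitute the benzylic chloride directly, outrunning addition to the volatile, unactivated dialkylalkyne. The fallback separates the two events; it sets out from 4 and returns at 5. Platinum-catalysed syn-diboration of 4 (B2pin2, Pt(PPh3)4, DMF, 80 °C) should give (Z)-2,3-bis(4,4,5,5-tetramethyl-1,3,2-dioxaborolan-2-yl)but-2-ene F9. A Suzuki–Miyaura mono-coupling of F9 with 3 as the limiting partner (Pd(OAc)2/SPhos, K3PO4, THF/H2O) should then give 5.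

Step 4. Transmetalation of the hindered tetrasubstituted alkenyl boronate may be slow, so that protodeboronation of 5 and hydrolysis or homocoupling of the benzylic chloride take over. The fallback inverts the polarity of the coupling; it sets out from 5 and 3 and returns at 6. Iododeboronation of 5 with retention (NaOH, then I2, THF, 0 °C) should give 2-(benzyloxy)-5-[(2Z)-3-iodo-2-methylbut-2-en-1-yl]-1,3-dimethoxybenzene F10. Chloride 3 is converted with zinc dust and LiCl in THF into [4-(benzyloxy)-3,5-dimethoxybenzyl]zinc chloride F11, which is not isolated. Negishi coupling of F10 with F11 (Pd(OAc)2/SPhos, THF, rt) should give 6 with retention of the olefin geometry.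

Further compounds
F1 | step 5 | 4-(benzyloxy)-3,5-dimethoxybenzaldehyde | COc1cc(C=O)cc(OC)c1OCc1ccccc1
F2 | step 5 | 1-[4-(benzyloxy)-3,5-dimethoxyphenyl]-2-methylbut-3-en-1-ol (racemic, syn/anti mixture) | COc1cc(C(O)C(C)C=C)cc(OC)c1OCc1ccccc1
F3 | step 5 | 1-[4-(benzyloxy)-3,5-dimethoxyphenyl]-2-methylbutane-1,4-diol (racemic, diastereomer mixture) | COc1cc(C(O)C(C)CCO)cc(OC)c1OCc1ccccc1
F4 | step 5 | 5-[4-(benzyloxy)-3,5-dimethoxyphenyl]-4-methyloxolan-2-one (racemic, C5 epimers) | COc1cc(C2OC(=O)CC2C)cc(OC)c1OCc1ccccc1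
F5 | step 5 | 3,4-trans-3-[4-(benzyloxy)-3,5-dimethoxybenzyl]-5-[4-(benzyloxy)-3,5-dimethoxyphenyl]-4-methyloxolan-2-one (racemic, one enantiomer drawn, C5 open) | COc1cc(C[C@@H](C(=O)O2)[C@@H](C)C2c3cc(OC)c(OCc4ccccc4)c(OC)c3)cc(OC)c1OCc1ccccc1
F6 | step 5 | 2-(4-hydroxy-3,5-dimethoxybenzyl)-4-(4-hydroxy-3,5-dimethoxyphenyl)-3-methylbutanoic acid (racemic, one enantiomer drawn) | COc1cc(C[C@@H](C(=O)O)[C@@H](C)Cc2cc(OC)c(O)c(OC)c2)cc(OC)c1O
F7 | step 5 | 2-(4-hydroxy-3,5-dimethoxybenzyl)-4-(4-hydroxy-3,5-dimethoxyphenyl)-3-methylbutan-1-ol (racemic, one enantiomer drawn) | COc1cc(C[C@@H](CO)[C@@H](C)Cc2cc(OC)c(O)c(OC)c2)cc(OC)c1O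
F8 | step 5 | 4,4'-[2-(iodomethyl)-3-methylbutane-1,4-diyl]bis(2,6-dimethoxyphenol) (racemic, one enantiomer drawn) | COc1cc(C[C@@H](CI)[C@@H](C)Cc2cc(OC)c(O)c(OC)c2)cc(OC)c1O
F9 | step 3 | (Z)-2,3-bis(4,4,5,5-tetramethyl-1,3,2-dioxaborolan-2-yl)but-2-ene | C/C(B1OC(C)(C)C(C)(C)O1)=C(\C)B1OC(C)(C)C(C)(C)O1
F10 | step 4 | 2-(benzyloxy)-5-[(2Z)-3-iodo-2-methylbut-2-en-1-yl]-1,3-dimethoxybenzene | C/C(Cc1cc(OC)c(OCc2ccccc2)c(OC)c1)=C(\C)I
F11 | step 4 | [4-(benzyloxy)-3,5-dimethoxybenzyl]zinc chloride (not isolated) | COc1cc(C[Zn]Cl)cc(OC)c1OCc1ccccc1
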